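**Retrosynthetic overview**

1. The C50 polyene is cut at C11=C12 and C11'=C12' (carotenoid numbering; unprimed = prenyl end, ring A; primed = diol end, ring B): two Wittig olefinations of the C10 dialdehyde 30 with the C20 phosphonium salts 29 and 17, each made from a cyclohexenyl triflate (27, 13) and the C5 stannyl dienol 15 by Stille coupling.
2. Ring B is cut at C3'–C4', the bond between its two plain methylenes, to give the acyclic vinyl ketone acid 6. A photoredox decarboxylative radical 6-endo cyclisation closes the carbocycle (step 4); ring A is closed the same way (step 16).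
3. Enabling feature: C4' is the allylic CH2 of the tetrasubstituted C5'=C6' olefin, so at the C6'-ketone level C4'=C5'–C6'=O is an enone whose other α-carbon, the quaternary C1', cannot enolise. C3' carries only hydrogens, so a carboxyl group on it can act as a traceless radical precursor.
4. Both antipodal end groups (2R and 2'S) come from one enantiomer of α-campholenic aldehyde 1. Its stereocentre carries two different CH2 arms (ring CH2–CH= and CH2–CHO); the arm that is oxidised to CO2H and lost becomes ring carbon C3 (C3'), the other becomes the side chain, which inverts the sense of chirality.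
5. Order of ring events: the cyclopentene of 1 is opened (steps 2 and 13), the six-membered ring B is closed (step 4), then the six-membered ring A (step 16); no other ring is formed.

Key step: step 4

Remark: 1 and 30 are taken as commercial (1 is also the ZnBr2 rearrangement product of the epoxide of (1R,5R)-α-pinene), and the Z isomers formed at the two Wittig double bonds are assumed to equilibrate thermally to the all-E polyene, as is usual for carotenoids.

**Ring B end group (steps 1–11)**

Step 1
Reactants: 1 (S)-α-campholenic aldehyde, 2-[(1S)-2,2,3-trimethylcyclopent-3-en-1-yl]acetaldehyde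
Product: 2 (4R)-1,5,5-trimethyl-4-(prop-2-en-1-yl)cyclopent-1-ene
Conditions: Ph3PCH3Br, KOt-Bu, THF, 0 °C to rt
Reagents that add atoms: methyltriphenylphosphonium bromide, C[P+](c1ccccc1)(c1ccccc1)c1ccccc1.[Br-]
Why: Wittig methylenation of the unhindered aldehyde should turn the CH2CHO arm into the allyl arm (the future side chain of ring B) without touching the remote stereocentre.

Step 2
Reactants: 2 (4R)-1,5,5-trimethyl-4-(prop-2-en-1-yl)cyclopent-1-ene
Product: 5 (3R)-4,4-dimethyl-5-oxo-3-(prop-2-en-1-yl)hexanoic acid, via ozonide 3 (not isolated), via keto aldehyde 4 (not isolated)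
Conditions: O3, CH2Cl2, −78 °C (Sudan Red 7B end point); Me2S, −78 °C to rt; then NaClO2, NaH2PO4, 2-methylbut-2-ene, t-BuOH/H2O, 0 °C to rt
Reagents that add atoms: ozone, [O-][O+]=O; sodium chlorite, [Na+].[O-]Cl=O
Why: Ozone should attack the electron-rich trisubstituted ring olefin much faster than the monosubstituted vinyl group (indicator-controlled ozonolysis), and buffered chlorite then oxidises only the aldehyde (Pinnick oxidation), so the former ring CH= carbon becomes the carboxyl that will later leave as CO2.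

Step 3
Reactants: 5 (3R)-4,4-dimethyl-5-oxo-3-(prop-2-en-1-yl)hexanoic acid
Product: 6 (3R)-4,4-dimethyl-5-oxo-3-(prop-2-en-1-yl)hept-6-enoic acid
Conditions: (CH2O)n, i-Pr2NH2+ CF3CO2− (1 equiv), CF3CO2H (10 mol %), THF, reflux
Reagents that add atoms: formaldehyde (as paraformaldehyde), C=O
Why: The methyl ketone has only one enolisable position because its other α-carbon is quaternary, so Mannich condensation with formaldehyde followed by β-elimination of the amine (α-methylenation of a ketone) should give the vinyl ketone regiospecifically.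

Step 4
Reactants: 6 (3R)-4,4-dimethyl-5-oxo-3-(prop-2-en-1-yl)hept-6-enoic acid
Product: 7 (3S)-2,2-dimethyl-3-(prop-2-en-1-yl)cyclohexan-1-one
Conditions: [Ir(dF(CF3)ppy)2(dtbbpy)]PF6 (1 mol %), K2HPO4 (1.2 equiv), DMF (0.01 M), 450 nm LEDs, rt, degassed
Reagents that add atoms: none
Why: The excited trivalent iridium photocatalyst oxidises the carboxylate of 6, loss of CO2 gives the primary radical at C3', and this adds 6-endo-trig to the terminal carbon C4' of the vinyl ketone; the α-keto radical at C5' is then reduced by the divalent iridium complex to the enolate and protonated, so the step is redox-neutral and leaves no functional group on either carbon of the new bond. The closest known reaction type is the photoredox decarboxylative conjugate addition of aliphatic acids to enones (Giese reaction), together with the endo-selective tin hydride cyclisations of 7-halohept-1-en-3-ones to cyclohexanones. The carbocycle of ring B is closed in the 6-endo-trig mode, with the ketone carbon C6' inside the ring. No stereocentre is formed: C2' comes unchanged from 1 and cannot epimerise, and C5' remains a methylene. The step needs 6-endo over 5-exo regioselectivity, which is secured because attack at C4' gives a conjugated α-keto radical whereas attack at C5' would give a primary radical. It also needs cyclisation to outrun intermolecular addition and attack on the allyl group, which is secured by the gem-dimethyl group at C1' (Thorpe–Ingold effect), by high dilution, and by the allyl olefin being reachable only through 4-exo or 5-endo modes.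

Step 5
Reactants: 7 (3S)-2,2-dimethyl-3-(prop-2-en-1-yl)cyclohexan-1-one
Product: 9 (3S)-2,2,6-trimethyl-3-(prop-2-en-1-yl)cyclohexan-1-one (both C6 epimers), via lithium enolate 8 (not isolated)
Conditions: LiN(i-Pr)2 (1.05 equiv), THF, −78 °C; MeI, −78 to 0 °C
Reagents that add atoms: iodomethane, CI
Why: Only C6 can be deprotonated because the other α-carbon is quaternary, and C-methylation of the kinetic enolate (enolate alkylation) installs the C5' methyl group; the new centre is an epimer mixture that is erased in step 6.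

Step 6
Reactants: 9 (3S)-2,2,6-trimethyl-3-(prop-2-en-1-yl)cyclohexan-1-one
Product: 11 (5S)-2,6,6-trimethyl-5-(prop-2-en-1-yl)cyclohex-1-en-1-yl trifluoromethanesulfonate, via potassium enolate 10 (not isolated)
Conditions: KN(SiMe3)2 (1.3 equiv), THF, −78 to 0 °C; PhNTf2, −78 °C to rt
Reagents that add atoms: N-phenylbis(trifluoromethanesulfonimide), O=S(=O)(N(c1ccccc1)S(=O)(=O)C(F)(F)F)C(F)(F)F
Why: Removal of the single remaining α-hydrogen and O-sulfonylation (enol triflate formation) should fix the tetrasubstituted C5'=C6' olefin regiospecifically and give the handle for the polyene.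

Step 7
Reactants: 11 (5S)-2,6,6-trimethyl-5-(prop-2-en-1-yl)cyclohex-1-en-1-yl trifluoromethanesulfonate
Product: 12 2-{2-[(1S)-2,2,4-trimethyl-3-(trifluoromethanesulfonyloxy)cyclohex-3-en-1-yl]ethylidene}propane-1,3-diyl diacetate
Conditions: 2-methylidenepropane-1,3-diyl diacetate (4 equiv), second-generation Hoveyda–Grubbs catalyst RuCl2(H2IMes)(=CH-C6H4-2-O-i-Pr) (5 mol %), CH2Cl2, 40 °C
Reagents that add atoms: 2-methylidenepropane-1,3-diyl diacetate, C=C(COC(C)=O)COC(C)=O
Why: Cross-metathesis of the terminal allyl olefin with an excess of the symmetrical 1,1-disubstituted olefin should give the trisubstituted alkene, which has no E/Z isomers because the new terminus carries two identical groups; the tetrasubstituted enol triflate olefin is inert to the ruthenium carbene.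

Step 8
Reactants: 12 2-{2-[(1S)-2,2,4-trimethyl-3-(trifluoromethanesulfonyloxy)cyclohex-3-en-1-yl]ethylidene}propane-1,3-diyl diacetate
Product: 13 (5S)-5-[4-hydroxy-3-(hydroxymethyl)but-2-en-1-yl]-2,6,6-trimethylcyclohex-1-en-1-yl trifluoromethanesulfonate
Conditions: K2CO3 (0.2 equiv), MeOH, 0 °C
Reagents that add atoms: none
Why: Transesterification frees the diol before the palladium step, because allylic acetates would ionise with zerovalent palladium, while the hindered vinyl triflate should survive catalytic carbonate at 0 °C.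

Step 9
Reactants: 14 (2E)-3-methylpent-2-en-4-yn-1-ol
Product: 15 (2E,4E)-3-methyl-5-(tributylstannyl)penta-2,4-dien-1-ol
Conditions: Bu3SnH, PdCl2(PPh3)2 (2 mol %), THF, 0 °C
Reagents that add atoms: tributyltin hydride, CCCC[SnH](CCCC)CCCC
Why: Palladium-catalysed hydrostannylation adds tin and hydrogen syn across the terminal alkyne with tin at the terminal carbon, which should give the (E)-vinylstannane with the existing (E)-olefin untouched.

Step 10
Reactants: 13 (5S)-5-[4-hydroxy-3-(hydroxymethyl)but-2-en-1-yl]-2,6,6-trimethylcyclohex-1-en-1-yl trifluoromethanesulfonate; 15 (2E,4E)-3-methyl-5-(tributylstannyl)penta-2,4-dien-1-ol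
Product: 16 (2E,4E)-5-{(5S)-5-[4-hydroxy-3-(hydroxymethyl)but-2-en-1-yl]-2,6,6-trimethylcyclohex-1-en-1-yl}-3-methylpenta-2,4-dien-1-ol
Conditions: Pd2(dba)3 (2.5 mol %), AsPh3 (20 mol %), NMP, 60 °C
Reagents that add atoms: none
Why: Stille coupling with retention of olefin geometry should join C6' to C7'; the weakly donating arsine in a polar solvent speeds transmetalation at the hindered vinyl palladium, and an intramolecular Heck reaction onto the side-chain olefin is excluded because it would create a bridgehead olefin.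

Step 11
Reactants: 16 (2E,4E)-5-{(5S)-5-[4-hydroxy-3-(hydroxymethyl)but-2-en-1-yl]-2,6,6-trimethylcyclohex-1-en-1-yl}-3-methylpenta-2,4-dien-1-ol
Product: 17 [(2E,4E)-5-{(5S)-5-[4-hydroxy-3-(hydroxymethyl)but-2-en-1-yl]-2,6,6-trimethylcyclohex-1-en-1-yl}-3-methylpenta-2,4-dien-1-yl]triphenylphosphonium bromide
Conditions: PPh3·HBr (1.0 equiv), MeOH, 0 °C to rt
Reagents that add atoms: triphenylphosphine hydrobromide, [Br-].[PH+](c1ccccc1)(c1ccccc1)c1ccccc1
Why: The dienylic alcohol ionises to a cation delocalised over the ring olefin and both chain olefins and is trapped by PPh3 at the primary terminus (the standard route to carotenoid Wittig salts), whereas the isolated allylic diol should ionise far more slowly.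

**Ring A end group (steps 12–20)**

Step 12
Reactants: 1 (S)-α-campholenic aldehyde, 2-[(1S)-2,2,3-trimethylcyclopent-3-en-1-yl]acetaldehyde
Product: 18 (S)-α-campholenic acid, 2-[(1S)-2,2,3-trimethylcyclopent-3-en-1-yl]acetic acid
Conditions: NaClO2, NaH2PO4, 2-methylbut-2-ene, t-BuOH/H2O, 0 °C to rt
Reagents that add atoms: sodium chlorite, [Na+].[O-]Cl=O
Why: Pinnick oxidation with a hypochlorite scavenger spares the ring olefin and converts the CH2CHO arm into the carboxyl that will be lost, so this arm, not the ring CH2, becomes ring carbon C3 of ring A.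

Step 13
Reactants: 18 (S)-α-campholenic acid, 2-[(1S)-2,2,3-trimethylcyclopent-3-en-1-yl]acetic acid
Product: 20 (3S)-4,4-dimethyl-5-oxo-3-(2-oxoethyl)hexanoic acid, via ozonide 19 (not isolated)
Conditions: O3, CH2Cl2, −78 °C; Me2S, −78 °C to rt; crude product used at once
Reagents that add atoms: ozone, [O-][O+]=O
Why: Ozonolysis with reductive work-up opens the only olefin to the methyl ketone (future C6/C5) and the aldehyde arm (future side chain); immediate use avoids aldol closure between these two groups.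

Step 14
Reactants: 20 (3S)-4,4-dimethyl-5-oxo-3-(2-oxoethyl)hexanoic acid
Product: 21 (3S)-4,4-dimethyl-3-(3-methylbut-2-en-1-yl)-5-oxohexanoic acid
Conditions: i-PrPPh3I (2.3 equiv), KN(SiMe3)2 (2.2 equiv), THF, 0 °C; then 20, −78 °C to rt; work-up at pH 3
Reagents that add atoms: isopropyltriphenylphosphonium iodide, CC(C)[P+](c1ccccc1)(c1ccccc1)c1ccccc1.[I-]
Why: The non-stabilised ylide should olefinate the aldehyde (Wittig reaction) far faster than the neopentyl-type methyl ketone, giving the prenyl side chain directly while the acid is carried as its carboxylate.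

Step 15
Reactants: 21 (3S)-4,4-dimethyl-3-(3-methylbut-2-en-1-yl)-5-oxohexanoic acid
Product: 22 (3S)-4,4-dimethyl-3-(3-methylbut-2-en-1-yl)-5-oxohept-6-enoic acid
Conditions: (CH2O)n, i-Pr2NH2+ CF3CO2− (1 equiv), CF3CO2H (10 mol %), THF, reflux
Reagents that add atoms: formaldehyde (as paraformaldehyde), C=O
Why: As in step 3, the only enolisable position of the ketone is the methyl group, so Mannich condensation and elimination (α-methylenation) should give the vinyl ketone.

Step 16
Reactants: 22 (3S)-4,4-dimethyl-3-(3-methylbut-2-en-1-yl)-5-oxohept-6-enoic acid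
Product: 23 (3R)-2,2-dimethyl-3-(3-methylbut-2-en-1-yl)cyclohexan-1-one
Conditions: [Ir(dF(CF3)ppy)2(dtbbpy)]PF6 (1 mol %), K2HPO4 (1.2 equiv), DMF (0.01 M), 450 nm LEDs, rt, degassed
Reagents that add atoms: none
Why: The same decarboxylative radical 6-endo-trig cyclisation as in step 4 (Giese-type) closes ring A at C3–C4; the prenyl olefin is out of reach of the C3 radical, and C2 is untouched.

Step 17
Reactants: 23 (3R)-2,2-dimethyl-3-(3-methylbut-2-en-1-yl)cyclohexan-1-one
Product: 25 (3R)-2,2,6-trimethyl-3-(3-methylbut-2-en-1-yl)cyclohexan-1-one (both C6 epimers), via lithium enolate 24 (not isolated)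
Conditions: LiN(i-Pr)2 (1.05 equiv), THF, −78 °C; MeI, −78 to 0 °C
Reagents that add atoms: iodomethane, CI
Why: Regiospecific enolate methylation at the only enolisable α-carbon installs the C5 methyl group; the epimer mixture is erased in step 18.

Step 18
Reactants: 25 (3R)-2,2,6-trimethyl-3-(3-methylbut-2-en-1-yl)cyclohexan-1-one
Product: 27 (5R)-2,6,6-trimethyl-5-(3-methylbut-2-en-1-yl)cyclohex-1-en-1-yl trifluoromethanesulfonate, via potassium enolate 26 (not isolated)
Conditions: KN(SiMe3)2 (1.3 equiv), THF, −78 to 0 °C; PhNTf2, −78 °C to rt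
Reagents that add atoms: N-phenylbis(trifluoromethanesulfonimide), O=S(=O)(N(c1ccccc1)S(=O)(=O)C(F)(F)F)C(F)(F)F
Why: Enol triflate formation at the single remaining α-hydrogen should fix the tetrasubstituted C5=C6 olefin of ring A.

Step 19
Reactants: 27 (5R)-2,6,6-trimethyl-5-(3-methylbut-2-en-1-yl)cyclohex-1-en-1-yl trifluoromethanesulfonate; 15 (2E,4E)-3-methyl-5-(tributylstannyl)penta-2,4-dien-1-ol
Product: 28 (2E,4E)-3-methyl-5-[(5R)-2,6,6-trimethyl-5-(3-methylbut-2-en-1-yl)cyclohex-1-en-1-yl]penta-2,4-dien-1-ol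
Conditions: Pd2(dba)3 (2.5 mol %), AsPh3 (20 mol %), NMP, 60 °C
Reagents that add atoms: none
Why: The same Stille coupling as in step 10 should join C6 to C7 with retention of the (E,E)-diene geometry; the trisubstituted prenyl olefin does not interfere.

Step 20
Reactants: 28 (2E,4E)-3-methyl-5-[(5R)-2,6,6-trimethyl-5-(3-methylbut-2-en-1-yl)cyclohex-1-en-1-yl]penta-2,4-dien-1-ol
Product: 29 {(2E,4E)-3-methyl-5-[(5R)-2,6,6-trimethyl-5-(3-methylbut-2-en-1-yl)cyclohex-1-en-1-yl]penta-2,4-dien-1-yl}triphenylphosphonium bromide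
Conditions: PPh3·HBr (1.0 equiv), MeOH, 0 °C to rt
Reagents that add atoms: triphenylphosphine hydrobromide, [Br-].[PH+](c1ccccc1)(c1ccccc1)c1ccccc1
Why: Ionisation of the dienylic alcohol and capture by PPh3 gives the allylic phosphonium salt, and isolated trisubstituted olefins such as the prenyl group are known to tolerate these conditions in acyclic carotenoid end groups.

**Polyene assembly (steps 21–22)**

Step 21
Reactants: 29 {(2E,4E)-3-methyl-5-[(5R)-2,6,6-trimethyl-5-(3-methylbut-2-en-1-yl)cyclohex-1-en-1-yl]penta-2,4-dien-1-yl}triphenylphosphonium bromide; 30 (2E,4E,6E)-2,7-dimethylocta-2,4,6-trienedial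
Product: 32 (2E,4E,6E,8E,10E,12E)-2,7,11-trimethyl-13-[(5R)-2,6,6-trimethyl-5-(3-methylbut-2-en-1-yl)cyclohex-1-en-1-yl]trideca-2,4,6,8,10,12-hexaenal, via phosphorus ylide 31 (not isolated)
Conditions: 30 (3 equiv), NaOMe (1.1 equiv), CH2Cl2/MeOH, 0 °C to rt, argon, dark; then heptane, reflux
Reagents that add atoms: none
Why: Wittig olefination with an excess of the symmetrical dialdehyde should stop at mono-condensation and form C11=C12, and the Z isomer of the new bond equilibrates thermally to the all-E polyenal.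

Step 22
Reactants: 17 [(2E,4E)-5-{(5S)-5-[4-hydroxy-3-(hydroxymethyl)but-2-en-1-yl]-2,6,6-trimethylcyclohex-1-en-1-yl}-3-methylpenta-2,4-dien-1-yl]triphenylphosphonium bromide; 32 (2E,4E,6E,8E,10E,12E)-2,7,11-trimethyl-13-[(5R)-2,6,6-trimethyl-5-(3-methylbut-2-en-1-yl)cyclohex-1-en-1-yl]trideca-2,4,6,8,10,12-hexaenal
Product: 34 (2R,2'S)-2'-[4-hydroxy-3-(hydroxymethyl)but-2-en-1-yl]-2-(3-methylbut-2-en-1-yl)-β,β-carotene (CNP0213288.1), via phosphorus ylide 33 (not isolated)
Conditions: 17 (1.2 equiv), NaOMe (1.3 equiv), CH2Cl2/MeOH, 0 °C to rt, argon, dark; then heptane/EtOH, reflux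
Reagents that add atoms: none
Why: The second Wittig olefination forms C11'=C12' and completes the C50 chain; free hydroxyl groups are tolerated in carotenoid Wittig couplings, and thermal equilibration should deliver the all-E target with both stereocentres untouched.

**Compound list**

1 | (S)-α-campholenic aldehyde, 2-[(1S)-2,2,3-trimethylcyclopent-3-en-1-yl]acetaldehyde | CC1=CC[C@@H](CC=O)C1(C)C | starting material
2 | (4R)-1,5,5-trimethyl-4-(prop-2-en-1-yl)cyclopent-1-ene | CC1=CC[C@@H](CC=C)C1(C)C | intermediate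
3 | secondary ozonide of 2 (1,2,4-trioxolane across the former ring olefin) | CC12OOC(O1)C[C@@H](CC=C)C2(C)C | intermediate
4 | (3R)-4,4-dimethyl-5-oxo-3-(prop-2-en-1-yl)hexanal | O=CC[C@@H](CC=C)C(C)(C)C(C)=O | intermediate
5 | (3R)-4,4-dimethyl-5-oxo-3-(prop-2-en-1-yl)hexanoic acid | OC(=O)C[C@@H](CC=C)C(C)(C)C(C)=O | intermediate
6 | (3R)-4,4-dimethyl-5-oxo-3-(prop-2-en-1-yl)hept-6-enoic acid | OC(=O)C[C@@H](CC=C)C(C)(C)C(=O)C=C | intermediate
7 | (3S)-2,2-dimethyl-3-(prop-2-en-1-yl)cyclohexan-1-one | O=C1CCC[C@@H](CC=C)C1(C)C | intermediate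
8 | lithium (5S)-6,6-dimethyl-5-(prop-2-en-1-yl)cyclohex-1-en-1-olate | [Li]OC1=CCC[C@@H](CC=C)C1(C)C | intermediate
9 | (3S)-2,2,6-trimethyl-3-(prop-2-en-1-yl)cyclohexan-1-one (both C6 epimers) | CC1CC[C@@H](CC=C)C(C)(C)C1=O | intermediate
10 | potassium (5S)-2,6,6-trimethyl-5-(prop-2-en-1-yl)cyclohex-1-en-1-olate | [K]OC1=C(C)CC[C@@H](CC=C)C1(C)C | intermediate
11 | (5S)-2,6,6-trimethyl-5-(prop-2-en-1-yl)cyclohex-1-en-1-yl trifluoromethanesulfonate | FC(F)(F)S(=O)(=O)OC1=C(C)CC[C@@H](CC=C)C1(C)C | intermediate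
12 | 2-{2-[(1S)-2,2,4-trimethyl-3-(trifluoromethanesulfonyloxy)cyclohex-3-en-1-yl]ethylidene}propane-1,3-diyl diacetate | CC(=O)OCC(COC(C)=O)=CC[C@@H]1CCC(C)=C(OS(=O)(=O)C(F)(F)F)C1(C)C | intermediate
13 | (5S)-5-[4-hydroxy-3-(hydroxymethyl)but-2-en-1-yl]-2,6,6-trimethylcyclohex-1-en-1-yl trifluoromethanesulfonate | OCC(CO)=CC[C@@H]1CCC(C)=C(OS(=O)(=O)C(F)(F)F)C1(C)C | intermediate
14 | (2E)-3-methylpent-2-en-4-yn-1-ol | C#C/C(C)=C/CO | starting material
15 | (2E,4E)-3-methyl-5-(tributylstannyl)penta-2,4-dien-1-ol | CCCC[Sn](CCCC)(CCCC)/C=C/C(C)=C/CO | intermediate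
16 | (2E,4E)-5-{(5S)-5-[4-hydroxy-3-(hydroxymethyl)but-2-en-1-yl]-2,6,6-trimethylcyclohex-1-en-1-yl}-3-methylpenta-2,4-dien-1-ol | OCC(CO)=CC[C@@H]1CCC(C)=C(/C=C/C(C)=C/CO)C1(C)C | intermediate
17 | [(2E,4E)-5-{(5S)-5-[4-hydroxy-3-(hydroxymethyl)but-2-en-1-yl]-2,6,6-trimethylcyclohex-1-en-1-yl}-3-methylpenta-2,4-dien-1-yl]triphenylphosphonium bromide | OCC(CO)=CC[C@@H]1CCC(C)=C(/C=C/C(C)=C/C[P+](c2ccccc2)(c2ccccc2)c2ccccc2)C1(C)C.[Br-] | intermediate
18 | (S)-α-campholenic acid, 2-[(1S)-2,2,3-trimethylcyclopent-3-en-1-yl]acetic acid | CC1=CC[C@@H](CC(O)=O)C1(C)C | intermediate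
19 | secondary ozonide of 18 (1,2,4-trioxolane across the former ring olefin) | CC12OOC(O1)C[C@@H](CC(O)=O)C2(C)C | intermediate
20 | (3S)-4,4-dimethyl-5-oxo-3-(2-oxoethyl)hexanoic acid | O=CC[C@@H](CC(O)=O)C(C)(C)C(C)=O | intermediate
21 | (3S)-4,4-dimethyl-3-(3-methylbut-2-en-1-yl)-5-oxohexanoic acid | CC(C)=CC[C@@H](CC(O)=O)C(C)(C)C(C)=O | intermediate
22 | (3S)-4,4-dimethyl-3-(3-methylbut-2-en-1-yl)-5-oxohept-6-enoic acid | CC(C)=CC[C@@H](CC(O)=O)C(C)(C)C(=O)C=C | intermediate
23 | (3R)-2,2-dimethyl-3-(3-methylbut-2-en-1-yl)cyclohexan-1-one | CC(C)=CC[C@H]1CCCC(=O)C1(C)C | intermediate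
24 | lithium (5R)-6,6-dimethyl-5-(3-methylbut-2-en-1-yl)cyclohex-1-en-1-olate | CC(C)=CC[C@H]1CCC=C(O[Li])C1(C)C | intermediate
25 | (3R)-2,2,6-trimethyl-3-(3-methylbut-2-en-1-yl)cyclohexan-1-one (both C6 epimers) | CC(C)=CC[C@H]1CCC(C)C(=O)C1(C)C | intermediate
26 | potassium (5R)-2,6,6-trimethyl-5-(3-methylbut-2-en-1-yl)cyclohex-1-en-1-olate | CC(C)=CC[C@H]1CCC(C)=C(O[K])C1(C)C | intermediate
27 | (5R)-2,6,6-trimethyl-5-(3-methylbut-2-en-1-yl)cyclohex-1-en-1-yl trifluoromethanesulfonate | CC(C)=CC[C@H]1CCC(C)=C(OS(=O)(=O)C(F)(F)F)C1(C)C | intermediate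
28 | (2E,4E)-3-methyl-5-[(5R)-2,6,6-trimethyl-5-(3-methylbut-2-en-1-yl)cyclohex-1-en-1-yl]penta-2,4-dien-1-ol | CC(C)=CC[C@H]1CCC(C)=C(/C=C/C(C)=C/CO)C1(C)C | intermediate
29 | {(2E,4E)-3-methyl-5-[(5R)-2,6,6-trimethyl-5-(3-methylbut-2-en-1-yl)cyclohex-1-en-1-yl]penta-2,4-dien-1-yl}triphenylphosphonium bromide | CC(C)=CC[C@H]1CCC(C)=C(/C=C/C(C)=C/C[P+](c2ccccc2)(c2ccccc2)c2ccccc2)C1(C)C.[Br-] | intermediate
30 | (2E,4E,6E)-2,7-dimethylocta-2,4,6-trienedial | O=C/C(C)=C/C=C/C=C(C)/C=O | starting material
31 | phosphorus ylide of 29, {(2E,4E)-3-methyl-5-[(5R)-2,6,6-trimethyl-5-(3-methylbut-2-en-1-yl)cyclohex-1-en-1-yl]penta-2,4-dien-1-ylidene}triphenylphosphorane | CC(C)=CC[C@H]1CCC(C)=C(/C=C/C(C)=C/C=P(c2ccccc2)(c2ccccc2)c2ccccc2)C1(C)C | intermediate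
32 | (2E,4E,6E,8E,10E,12E)-2,7,11-trimethyl-13-[(5R)-2,6,6-trimethyl-5-(3-methylbut-2-en-1-yl)cyclohex-1-en-1-yl]trideca-2,4,6,8,10,12-hexaenal | CC(C)=CC[C@H]1CCC(C)=C(/C=C/C(C)=C/C=C/C(C)=C/C=C/C=C(C)/C=O)C1(C)C | intermediate
33 | phosphorus ylide of 17, [(2E,4E)-5-{(5S)-5-[4-hydroxy-3-(hydroxymethyl)but-2-en-1-yl]-2,6,6-trimethylcyclohex-1-en-1-yl}-3-methylpenta-2,4-dien-1-ylidene]triphenylphosphorane | OCC(CO)=CC[C@@H]1CCC(C)=C(/C=C/C(C)=C/C=P(c2ccccc2)(c2ccccc2)c2ccccc2)C1(C)C | intermediate
34 | (2R,2'S)-2'-[4-hydroxy-3-(hydroxymethyl)but-2-en-1-yl]-2-(3-methylbut-2-en-1-yl)-β,β-carotene (CNP0213288.1) | CC(C)=CC[C@H]1CCC(C)=C(/C=C/C(C)=C/C=C/C(C)=C/C=C/C=C(C)/C=C/C=C(C)/C=C/C2=C(C)CC[C@@H](CC=C(CO)CO)C2(C)C)C1(C)C | target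

**Step count and risks**

Total step count: 22.
Longest linear sequence: 11 steps (1 → 34 through steps 1–8, 10, 11 and 22; the ring A branch through steps 12–22 is equally long).

Steps most likely to fail:

1. Step 4 (and its ring A twin, step 16). Single-electron oxidation of a primary carboxylate by the excited photocatalyst may be slow, so that back electron transfer and radical oligomerisation of the vinyl ketone outrun the cyclisation. The fallback sets out from 6 and changes the radical generation from oxidative to reductive. Esterification with N-hydroxyphthalimide (N,N'-diisopropylcarbodiimide, catalytic DMAP, CH2Cl2) would give the redox-active ester 1,3-dioxoisoindolin-2-yl (3R)-4,4-dimethyl-5-oxo-3-(prop-2-en-1-yl)hept-6-enoate F1. Its reductive fragmentation (Ru(bpy)3(PF6)2, Hantzsch ester, i-Pr2NEt, CH2Cl2, blue LEDs, high dilution) releases the same C3' radical, which cyclises 6-endo and is reduced by the Hantzsch ester. The route is rejoined at 7.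

2. Step 10 (and its twin, step 19). Oxidative addition and transmetalation at the tetrasubstituted, doubly flanked triflate may be so slow that protodestannylation and homocoupling consume the stannane. The fallback sets out from 13 and builds C7'–C11' stepwise without an organotin reagent. A Heck reaction with but-3-en-2-one (Pd(OAc)2, PPh3, Et3N, DMF, 70 °C) would give (3E)-4-{(5S)-5-[4-hydroxy-3-(hydroxymethyl)but-2-en-1-yl]-2,6,6-trimethylcyclohex-1-en-1-yl}but-3-en-2-one F2. Addition of vinylmagnesium bromide (excess, to cover the diol; THF, −78 to 0 °C) would give (1E)-1-{(5S)-5-[4-hydroxy-3-(hydroxymethyl)but-2-en-1-yl]-2,6,6-trimethylcyclohex-1-en-1-yl}-3-methylpenta-1,4-dien-3-ol F3. PPh3·HBr in methanol converts this tertiary divinyl carbinol, with allylic transposition, directly into the phosphonium salt. The route is rejoined at 17.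

3. Step 2. Discrimination between the ring olefin and the vinyl group by ozone may be incomplete, so that the allyl arm is also cleaved. The fallback sets out from 2 and replaces the kinetic ozone selectivity by an electronically controlled epoxidation. m-Chloroperbenzoic acid (NaHCO3, CH2Cl2, 0 °C) should epoxidise only the trisubstituted olefin to (3R)-1,2,2-trimethyl-3-(prop-2-en-1-yl)-6-oxabicyclo[3.1.0]hexane F4. Periodic acid (H5IO6, THF/H2O) cleaves the epoxide to the keto aldehyde, rejoining the route at 4, which is oxidised with NaClO2 as in the second half of step 2.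

**Further compounds**

F1 | step 4 | 1,3-dioxoisoindolin-2-yl (3R)-4,4-dimethyl-5-oxo-3-(prop-2-en-1-yl)hept-6-enoate | O=C(C[C@@H](CC=C)C(C)(C)C(=O)C=C)ON1C(=O)c2ccccc2C1=O
F2 | step 10 | (3E)-4-{(5S)-5-[4-hydroxy-3-(hydroxymethyl)but-2-en-1-yl]-2,6,6-trimethylcyclohex-1-en-1-yl}but-3-en-2-one | CC(=O)/C=C/C1=C(C)CC[C@@H](CC=C(CO)CO)C1(C)C
F3 | step 10 | (1E)-1-{(5S)-5-[4-hydroxy-3-(hydroxymethyl)but-2-en-1-yl]-2,6,6-trimethylcyclohex-1-en-1-yl}-3-methylpenta-1,4-dien-3-ol (both C3 epimers) | C=CC(C)(O)/C=C/C1=C(C)CC[C@@H](CC=C(CO)CO)C1(C)C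
F4 | step 2 | (3R)-1,2,2-trimethyl-3-(prop-2-en-1-yl)-6-oxabicyclo[3.1.0]hexane (both epoxide faces) | CC12OC1C[C@@H](CC=C)C2(C)C
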